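Everything rests on cutting C7–C7a, so that the benzene ring of the indole is grown onto an intact pyrrole ring. The feature exploited is the C7–H/C6–Br pair adjoining C7a, the pyrrole alpha carbon. A terminal bromoalkyne leaves exactly this pattern if its bromine slides from C7 to C6 on gold and C7a then captures the vinylidene carbon C7. One catalytic operation therefore closes the six-membered ring and positions the C6 bromine, while the C4 bromine arrives on the alkene. The precursor is a 1-tosylpyrrole bearing at C3 an (E)-1,4-dibromobut-1-en-3-ynyl chain, with ring and alkyne cis. Detosylation and NBS bromination at C3 and C2 complete the target.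

Key step: step 6

Remark: atoms of the open-chain compounds carry the indole numbers they will have in the target (chain C4–C7, pyrrole alpha carbon C7a). Tosyl (Ts) means 4-methylphenylsulfonyl.

Step 1
Reactants: 1 1H-pyrrole-3-carbaldehyde; 2 4-toluenesulfonyl chloride
Product: 3 1-tosylpyrrole-3-carbaldehyde
Conditions: TsCl, Et3N, DMAP (cat.), CH2Cl2, 0 °C to rt
Reagents that add atoms: 4-toluenesulfonyl chloride, Cc1ccc(cc1)S(=O)(=O)Cl
Why: N-sulfonylation of an acidified pyrrole N–H under DMAP catalysis, which installs the group that later shields the ring from IBr, NBS and gold.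

Step 2
Reactants: 3 1-tosylpyrrole-3-carbaldehyde; 4 dimethyl (1-diazo-2-oxopropyl)phosphonate
Product: 5 3-ethynyl-1-tosylpyrrole
Conditions: 4, K2CO3, MeOH/THF, 0 °C to rt
Reagents that add atoms: dimethyl (1-diazo-2-oxopropyl)phosphonate, COP(=O)(OC)C(=[N+]=[N-])C(C)=O
Why: Seyferth–Gilbert homologation in its Ohira–Bestmann form (deacylation of the reagent, phosphonate olefination of the aldehyde, loss of N2, 1,2-hydrogen shift), fast on this electron-poor aldehyde and stopped at full conversion so that methanolysis of the sulfonamide cannot compete.

Step 3
Reactants: 5 3-ethynyl-1-tosylpyrrole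
Product: 6 3-[(E)-1-bromo-2-iodoethenyl]-1-tosylpyrrole (Br and I trans, pyrrole ring cis to I)
Conditions: IBr, CH2Cl2, −78 to 0 °C, dark
Reagents that add atoms: iodine monobromide, BrI
Why: Electrophilic anti iodobromination of a terminal aryl-type alkyne, in which iodine bridges the triple bond and ends on terminal C5 while bromide opens the bridge from the opposite face at the pyrrolyl-stabilised C4 (Markovnikov), fixing the (E)-geometry and leaving the sulfonyl-deactivated ring untouched at this temperature.

Step 4
Reactants: 6 3-[(E)-1-bromo-2-iodoethenyl]-1-tosylpyrrole; 7 trimethylsilylacetylene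
Product: 8 3-[(E)-1-bromo-4-(trimethylsilyl)but-1-en-3-ynyl]-1-tosylpyrrole (pyrrole ring cis to the alkyne)
Conditions: 7, PdCl2(PPh3)2 (cat.), CuI (cat.), Et3N, THF, 0 °C to rt
Reagents that add atoms: trimethylsilylacetylene, C#C[Si](C)(C)C
Why: Sonogashira coupling in which zerovalent palladium inserts into the terminal C5–I bond far faster than into the hindered C4–Br bond and with retention of geometry, so halogen identity decides the site, and base-induced HBr loss is slow because H5 and the C4 bromine are syn.

Step 5
Reactants: 8 3-[(E)-1-bromo-4-(trimethylsilyl)but-1-en-3-ynyl]-1-tosylpyrrole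
Product: 9 3-[(E)-1,4-dibromobut-1-en-3-ynyl]-1-tosylpyrrole (pyrrole ring cis to the bromoethynyl group)
Conditions: NBS, AgNO3 (cat.), acetone, rt, dark
Reagents that add atoms: N-bromosuccinimide, O=C1CCC(=O)N1Br
Why: Silver-catalysed bromodesilylation of an alkynylsilane, in which AgNO3 labilises the C(sp)–Si bond and NBS transfers electrophilic bromine to that carbon, a standard one-step entry to 1-bromoalkynes that spares the bromoalkene and the deactivated pyrrole.

Step 6
Reactants: 9 3-[(E)-1,4-dibromobut-1-en-3-ynyl]-1-tosylpyrrole
Product: 11 4,6-dibromo-1-tosylindole, via AuCl bromovinylidene complex 10 (not isolated)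
Conditions: AuCl (5–10 mol %), toluene (dilute), 80 °C, Ar
Reagents that add atoms: none
Why: Coordination of AuCl to the C6≡C7 triple bond triggers a 1,2-shift of bromine from C7 to C6 and produces complex 10, in which C7 is an electrophilic, gold-bound carbene carbon. C7a lies within bonding distance because the (E)-alkene holds the pyrrole ring and the former alkyne on the same side, so it adds to C7; deprotonation at C7a then rearomatises the five-membered ring and protonolysis of the C7–Au bond releases 11 and the catalyst. The closest known reaction type is the AuCl-catalysed cycloisomerisation of ortho-(haloethynyl)biaryls to halophenanthrenes with 1,2-halide migration, supported by the tungsten-vinylidene closure of (iodoethynyl)styrenes to iodonaphthalenes. The benzene ring closes in the 6-endo-dig sense relative to the original alkyne, equally viewed as a six-electron electrocyclisation of the C7a=C3a–C4=C5–C6=C7 dienyl vinylidene, and no stereocentre is created. The step needs migration before closure, since attack on the carbon still carrying bromine would misplace that bromine at C7, and ligand-free AuCl in a non-polar solvent favours the vinylidene path where hard Lewis acids do not. It also needs alpha rather than beta closure, which the substrate secures because only C7a=C3a is a formal double bond conjugated with the chain and beta closure would end in a non-benzenoid, ortho-quinoid framework.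

Step 7
Reactants: 11 4,6-dibromo-1-tosylindole
Product: 12 4,6-dibromo-1H-indole
Conditions: NaOH (aq), THF/MeOH, 60 °C
Reagents that add atoms: none
Why: Alkaline hydrolysis of an N-sulfonylindole, in which hydroxide attacks sulfur and expels an indolide made a better leaving group by two bromines; the aryl bromides are inert, and aqueous hydroxide prevents build-up of a methylating sulfonate ester.

Step 8
Reactants: 12 4,6-dibromo-1H-indole
Product: 14 2,3,4,6-tetrabromo-1H-indole, via 3,4,6-tribromo-1H-indole 13 (not isolated)
Conditions: NBS (2 equiv), silica gel, CH2Cl2 (dry), 0 °C to rt, dark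
Reagents that add atoms: N-bromosuccinimide, O=C1CCC(=O)N1Br
Why: Sequential electrophilic aromatic bromination of a free indole, in which the enamine-like C3 reacts first and the second equivalent takes C2, the only activated position left, because C5 and C7 sit on a ring deactivated and shielded by its two bromines.

Compound list
1 | 1H-pyrrole-3-carbaldehyde | O=Cc1cc[nH]c1 | starting material
2 | 4-toluenesulfonyl chloride | Cc1ccc(cc1)S(=O)(=O)Cl | starting material
3 | 1-tosylpyrrole-3-carbaldehyde | Cc1ccc(cc1)S(=O)(=O)n1ccc(C=O)c1 | intermediate
4 | dimethyl (1-diazo-2-oxopropyl)phosphonate | COP(=O)(OC)C(=[N+]=[N-])C(C)=O | starting material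
5 | 3-ethynyl-1-tosylpyrrole | Cc1ccc(cc1)S(=O)(=O)n1ccc(C#C)c1 | intermediate
6 | 3-[(E)-1-bromo-2-iodoethenyl]-1-tosylpyrrole | Cc1ccc(cc1)S(=O)(=O)n1ccc(c1)/C(Br)=C\I | intermediate
7 | trimethylsilylacetylene | C#C[Si](C)(C)C | starting material
8 | 3-[(E)-1-bromo-4-(trimethylsilyl)but-1-en-3-ynyl]-1-tosylpyrrole | Cc1ccc(cc1)S(=O)(=O)n1ccc(c1)/C(Br)=C\C#C[Si](C)(C)C | intermediate
9 | 3-[(E)-1,4-dibromobut-1-en-3-ynyl]-1-tosylpyrrole | Cc1ccc(cc1)S(=O)(=O)n1ccc(c1)/C(Br)=C\C#CBr | intermediate
10 | AuCl bromovinylidene complex of 9 (Br shifted to C6, C7=AuCl, (E)-alkene retained) | Cc1ccc(cc1)S(=O)(=O)n1ccc(c1)/C(Br)=C\C(Br)=C=[Au]Cl | intermediate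
11 | 4,6-dibromo-1-tosylindole | Cc1ccc(cc1)S(=O)(=O)n1ccc2c(Br)cc(Br)cc21 | intermediate
12 | 4,6-dibromo-1H-indole | Brc1cc(Br)c2cc[nH]c2c1 | intermediate
13 | 3,4,6-tribromo-1H-indole | Brc1cc(Br)c2c(Br)c[nH]c2c1 | intermediate
14 | 2,3,4,6-tetrabromo-1H-indole | Brc1cc(Br)c2c(Br)c(Br)[nH]c2c1 | target

Total step count: 8. Longest linear sequence: 8 (steps 1–8 from 1).

Steps most likely to fail

1. Step 6. Ring closure may outrun the bromine shift, so that bromine stays on the carbon that bonds to C7a. Alternatively, attack by the sulfonyl-deactivated and sterically flanked alpha carbon may be so slow that the catalyst decays and the bromoalkyne oligomerises. The fallback sets out from 8 and returns at 11, and it separates ring closure from bromine placement.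
   - Brief K2CO3/MeOH treatment of 8 removes silicon and should give 3-[(E)-1-bromobut-1-en-3-ynyl]-1-tosylpyrrole F1.
   - PtCl2-catalysed cycloisomerisation in toluene at 80 °C should give 4-bromo-1-tosylindole F2. This is hydroarylation of a terminal alkyne, where π-activation and vinylidene paths converge on one product.
   - Sterically governed C–H borylation uses B2pin2, [Ir(OMe)(cod)]2 and 4,4'-di-tert-butyl-2,2'-bipyridine in THF at 80 °C. It addresses C6, the only C–H without an ortho or peri substituent, and should give 4-bromo-6-(4,4,5,5-tetramethyl-1,3,2-dioxaborolan-2-yl)-1-tosylindole F3.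
   - CuBr2 in aqueous methanol at 80 °C then exchanges boron for bromine and delivers 11.

2. Step 4. The alkenylpalladium intermediate may lose both vicinal halogens and revert to the alkyne. The alkene geometry may also erode, or the alkyne may homocouple under copper/amine conditions. The fallback sets out from 6 and 7 and returns at 8. It replaces the copper/amine manifold with a preformed organozinc nucleophile.
   - Compound 7 is deprotonated with n-BuLi in THF at −78 °C to lithium (trimethylsilyl)acetylide F4.
   - F4 is transmetalated with ZnCl2 to chloro[(trimethylsilyl)ethynyl]zinc F5.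
   - F5 is coupled with 6 under Pd(PPh3)4 catalysis at 0 °C to rt (Negishi coupling). Fast transmetalation shortens the lifetime of the bromine-bearing alkenylpalladium species, and neither base nor copper is present.

3. Step 3. Anti selectivity may be incomplete if an open, pyrrolyl-stabilised vinyl cation intervenes. Halogen scrambling through disproportionation of IBr and light-induced reversal of the addition are further risks. The fallback sets out from 5 and returns at 8.
   - Bu4NBr3 in CH2Cl2 at rt adds bromine by a concerted anti pathway that involves no free cation and should give 3-[(E)-1,2-dibromoethenyl]-1-tosylpyrrole F6.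
   - F6 is coupled with 7 under PdCl2(PPh3)2/CuI/Et3N. Site selection then rests on the steric difference between the terminal C5–Br and the ring-flanked C4–Br.

Further compounds
F1 | step 6 | 3-[(E)-1-bromobut-1-en-3-ynyl]-1-tosylpyrrole | Cc1ccc(cc1)S(=O)(=O)n1ccc(c1)/C(Br)=C\C#C
F2 | step 6 | 4-bromo-1-tosylindole | Cc1ccc(cc1)S(=O)(=O)n1ccc2c(Br)cccc21
F3 | step 6 | 4-bromo-6-(4,4,5,5-tetramethyl-1,3,2-dioxaborolan-2-yl)-1-tosylindole | Cc1ccc(cc1)S(=O)(=O)n1ccc2c(Br)cc(cc21)B1OC(C)(C)C(C)(C)O1
F4 | step 4 | lithium (trimethylsilyl)acetylide | C[Si](C)(C)C#C[Li]
F5 | step 4 | chloro[(trimethylsilyl)ethynyl]zinc | C[Si](C)(C)C#C[Zn]Cl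
F6 | step 3 | 3-[(E)-1,2-dibromoethenyl]-1-tosylpyrrole | Cc1ccc(cc1)S(=O)(=O)n1ccc(c1)/C(Br)=C\Br
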